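Late in the runs, at 90.0 s, Tuesday's flask had lost 27.0 mM of J and Sunday's 25.0 mM. Dividing one by the other removes the time and leaves a reading of 1.08, although Tuesday's flask held half the J and twice the X.

| flask | J | X | remark | time |
|---|---|---|---|---|
| Sunday's | 0.10 M | 0.050 mM | run made earlier |  |
| Friday's | 0.10 M | 0.075 mM | run made earlier |  |
| Tuesday's | 0.050 M | 0.10 mM | run made earlier |  |
| flask | 0.10 M | 0.100 mM |  | 2.0 min |

- Sunday's (time / s: J / %, Q / %): 10.0: 99, 1; 20.0: 95, 4; 30.0: 92, 7; 50.0: 82, 12; 80.0: 77, 19; 90.0: 75, 22
- Friday's (time / s: J / %, Q / %): 10.0: 97, 4; 12.0: 95, 2; 20.0: 95, 3; 40.0: 86, 12; 60.0: 78, 19; 90.0: 72, 23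
- Tuesday's (time / s: J / %, Q / %): 10.0: 94, 8; 15.0: 92, 9; 25.0: 87, 13; 50.0: 71, 26; 90.0: 46, 42

(standard deviation of a reading: 2 percentage points)

- X is the free proton; pH is minus the decimal logarithm of its molar concentration
- solid, in amounts per volume of the solution: J
- at the start none of J is in solution
- what has only dissolved of J counts as not reacted

* part of the J that has reacted (what has only dissolved counts as not reacted) at 2.0 min
* pH of the solution at 2.0 min

Across these runs, then, the loss of J looks zero-order, with no visible answer to X or to the charge of J. The J reacted per second at the last reading, averaged over the three runs, is here called the feed rate, 0.296 mM s⁻¹. Over 2.0 min it gives 35.6% of the flask's charge as reacted, on this reckoning.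

The weak link is the straight line carried beyond the last reading. Tuesday's readings hold that rate down to 23.0 mM of J left, while on this reckoning the flask at 2.0 min holds about 64.4 mM, more than that, so in J left the line is not carried below the range where it was read.

The forecast gives 38%, a little above this reckoning, and pH 4, holding that “X is catalytic, not consumed”. This reckoning commits to no pH of its own, since no run read X.

The flask gives 37.3% reacted and pH 2.57. At 2.00 min X stands at 2684% of its own charge.

    D → Z + Q (k = 1.30 × 10⁻⁴ s⁻¹)
    J ⇌ D, rate k2*(cs2 - [D]) while solid is left; crystals form when [D] > cs2 (solubility = 37.0 mM, k = 0.00840 s⁻¹)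
    D + X → Z + X + Q (k = 14000 M⁻¹ s⁻¹)
    Q ⇌ E (K = 0.590, k = 0.00860 s⁻¹)
    Z ⇌ L + X, settled at all times (K = 2.00 × 10⁻⁴ M)

For the neighbour flask with 0.25 M of J, the feed rate over the same time gives 14.2%, and that flask shows 14.9%.

(The data stem from a simulated flask with constants of no real substance.)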